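**Plan**
- Numbering the chain C1 (ester) to C5 (ArCH2), with ring A on C3 and ring B on C5, the C2 carbinol, C3 methine and C4 ketone form a β-hydroxy ketone. This is an opened 2-isoxazoline whose ring atoms 5, 4 and 3 are C2, C3 and C4.
- Retrosynthesis: re-close the N–O bond, take C1 back to CH2OH, then cut C3–C4 and C2–O in one [3+2] operation into a ring B arylacetonitrile oxide and a ring A (E)-cinnamyl alcohol.
- Forward: the ring B arm (silylation, Stille prenylation, ester → aldehyde → oxime → hydroximoyl chloride) and the ring A arm (silylation, ester → allylic alcohol) converge in the cycloaddition, which closes the only ring made. C1 is then oxidised and methylated, the phenols are freed and the isoxazoline is opened last.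
- Stereochemistry: the C2/C3 relative configuration comes from the E alkene (suprafacial addition) and the absolute configuration from (R,R)-diisopropyl tartrate on the zinc alkoxide of the C1 hydroxyl. Both centres stay locked in the ring until the final, neutral step.

Key step: step 8

Abbreviations: TBS = tert-butyldimethylsilyl; prenyl = 3-methylbut-2-en-1-yl.

Remark on the chemistry: the (R,R)-tartrate is assumed to impose the same facial sense on the aryl-substituted allylic alkoxide as on allyl alcohol and (E)-but-2-en-1-ol, which corresponds to the (4R,5R)-isoxazoline. If the sense proved opposite, the (S,S)-ester would be used with no other change. The C=N geometry of 6 and 7 is left undefined because it is lost in the nitrile oxide.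

**Route**

Step 1
Reactants: 1 methyl 2-(3-bromo-4-hydroxyphenyl)acetate
Product: 2 methyl 2-[3-bromo-4-(tert-butyldimethylsilyloxy)phenyl]acetate
Conditions: TBSCl, imidazole, DMF, rt
Reagents that add atoms: tert-butyldimethylsilyl chloride, CC(C)(C)[Si](C)(C)Cl
Why: Silyl ether formation on a phenol with TBSCl/imidazole is routine, and it masks the acidic phenol for the organometallic steps that follow.

Step 2
Reactants: 2 methyl 2-[3-bromo-4-(tert-butyldimethylsilyloxy)phenyl]acetate; 3 tributyl(3-methylbut-2-en-1-yl)stannane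
Product: 4 methyl 2-[4-(tert-butyldimethylsilyloxy)-3-(3-methylbut-2-en-1-yl)phenyl]acetate
Conditions: Pd(PPh3)4 (5 mol %), DMF, 95 °C
Reagents that add atoms: none
Why: Stille cross-coupling of an aryl bromide with an allylic stannane under zerovalent palladium catalysis should transfer the prenyl group at its tin-bearing carbon, and the base-free conditions leave the methyl ester and the aryl silyl ether untouched.

Step 3
Reactants: 4 methyl 2-[4-(tert-butyldimethylsilyloxy)-3-(3-methylbut-2-en-1-yl)phenyl]acetate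
Product: 5 2-[4-(tert-butyldimethylsilyloxy)-3-(3-methylbut-2-en-1-yl)phenyl]acetaldehyde
Conditions: i-Bu2AlH (1.1 equiv), CH2Cl2, −78 °C; MeOH, then aq. potassium sodium tartrate; used crude at once
Reagents that add atoms: none
Why: Partial reduction of a methyl ester with i-Bu2AlH at −78 °C stops at the aluminium hemiacetal, which releases the aldehyde only on work-up; the self-condensing arylacetaldehyde is carried on without storage.

Step 4
Reactants: 5 2-[4-(tert-butyldimethylsilyloxy)-3-(3-methylbut-2-en-1-yl)phenyl]acetaldehyde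
Product: 6 2-[4-(tert-butyldimethylsilyloxy)-3-(3-methylbut-2-en-1-yl)phenyl]acetaldehyde oxime (E/Z mixture)
Conditions: NH2OH·HCl, NaOAc, EtOH/H2O, rt
Reagents that add atoms: hydroxylamine hydrochloride, Cl.NO
Why: Oximation of an aldehyde in acetate-buffered ethanol is fast and mild enough for the aryl silyl ether, and the E/Z mixture is of no consequence.

Step 5
Reactants: 6 2-[4-(tert-butyldimethylsilyloxy)-3-(3-methylbut-2-en-1-yl)phenyl]acetaldehyde oxime
Product: 7 N-hydroxy-2-[4-(tert-butyldimethylsilyloxy)-3-(3-methylbut-2-en-1-yl)phenyl]acetimidoyl chloride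
Conditions: NCS (1.05 equiv), DMF, 0 °C → rt; used crude
Reagents that add atoms: N-chlorosuccinimide, O=C1CCC(=O)N1Cl
Why: Chlorination of an aldoxime C–H with NCS in DMF gives the hydroximoyl chloride and should outpace attack on the trisubstituted alkene or the silyloxyarene, as it does when alkenyl oximes are chlorinated for intramolecular nitrile oxide cycloadditions.

Step 6
Reactants: 8 methyl (E)-3-(4-hydroxyphenyl)prop-2-enoate (methyl p-coumarate)
Product: 9 methyl (E)-3-[4-(tert-butyldimethylsilyloxy)phenyl]prop-2-enoate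
Conditions: TBSCl, imidazole, DMF, rt
Reagents that add atoms: tert-butyldimethylsilyl chloride, CC(C)(C)[Si](C)(C)Cl
Why: Phenol silylation with TBSCl/imidazole, as in step 1.

Step 7
Reactants: 9 methyl (E)-3-[4-(tert-butyldimethylsilyloxy)phenyl]prop-2-enoate
Product: 10 (E)-3-[4-(tert-butyldimethylsilyloxy)phenyl]prop-2-en-1-ol
Conditions: i-Bu2AlH (2.2 equiv), CH2Cl2, −78 → 0 °C; aq. potassium sodium tartrate
Reagents that add atoms: none
Why: 1,2-Reduction of an α,β-unsaturated ester with i-Bu2AlH gives the allylic alcohol with the E geometry retained.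

Step 8
Reactants: 7 N-hydroxy-2-[4-(tert-butyldimethylsilyloxy)-3-(3-methylbut-2-en-1-yl)phenyl]acetimidoyl chloride; 10 (E)-3-[4-(tert-butyldimethylsilyloxy)phenyl]prop-2-en-1-ol
Product: 13 [(4R,5R)-3-{[4-(tert-butyldimethylsilyloxy)-3-(3-methylbut-2-en-1-yl)phenyl]methyl}-4-[4-(tert-butyldimethylsilyloxy)phenyl]-4,5-dihydroisoxazol-5-yl]methanol, via ethylzinc alkoxide 11 (not isolated), via nitrile oxide 12 (not isolated)
Conditions: 10, Et2Zn (1.0 equiv), CHCl3, 0 °C; (R,R)-diisopropyl tartrate (1.0 equiv); Et2Zn (1.0 equiv); 1,4-dioxane (additive); 7 (1.1 equiv) added slowly, 0 °C; aq. NH4Cl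
Reagents that add atoms: none
Why: Et2Zn turns 10 into the ethylzinc alkoxide 11, the tartrate diol then links this zinc to a second zinc centre, and the remaining ethylzinc base removes HCl from 7 so that the nitrile oxide 12 is released on the same chiral dizinc template and adds to the alkene in a concerted, suprafacial [3+2] cycloaddition. The closest known reaction type is the zinc-alkoxide-directed, tartrate-mediated asymmetric nitrile oxide cycloaddition to allyl alcohol and to (E)-γ-substituted allylic alcohols. The one ring formed, the 2-isoxazoline, closes intermolecularly by [3+2] annulation, the chain bonds C3–C4 (ring C4–C3) and C2–O (ring C5–O1) being made in the same step. Of the two new stereocentres, ring C4 and C5 (chain C3 and C2), the trans relationship follows stereospecifically from the E geometry of 10, and the absolute sense comes from the (R,R)-tartrate, which leaves one alkene face open and is expected to give the (4R,5R) isomer. The step needs regioselectivity for oxygen at the carbinol-side carbon, which coordination of the dipole oxygen to the zinc held by the C1 alkoxide should secure against the styrene-type electronic preference for oxygen at the aryl-bearing carbon. It also needs chemoselectivity: the unactivated, non-coordinating trisubstituted prenyl alkene should not compete, and slow addition of 7 keeps 12 dilute so that dimerisation to the furoxan is held back.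

Step 9
Reactants: 13 [(4R,5R)-3-{[4-(tert-butyldimethylsilyloxy)-3-(3-methylbut-2-en-1-yl)phenyl]methyl}-4-[4-(tert-butyldimethylsilyloxy)phenyl]-4,5-dihydroisoxazol-5-yl]methanol
Product: 15 (4R,5R)-3-{[4-(tert-butyldimethylsilyloxy)-3-(3-methylbut-2-en-1-yl)phenyl]methyl}-4-[4-(tert-butyldimethylsilyloxy)phenyl]-4,5-dihydroisoxazole-5-carboxylic acid, via isoxazoline aldehyde 14 (not isolated)
Conditions: TEMPO (0.2 equiv), PhI(OAc)2 (2.5 equiv), MeCN/CH2Cl2/H2O, rt
Reagents that add atoms: water, O
Why: TEMPO-catalysed oxoammonium oxidation with PhI(OAc)2 in wet solvent takes a primary alcohol through the aldehyde hydrate to the acid without touching the alkene, the C=N bond or the silyl ethers, and the weakly acidic medium and the favoured trans arrangement should keep ring C5 intact; the oxidation is done here because free phenols would not survive it.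

Step 10
Reactants: 15 (4R,5R)-3-{[4-(tert-butyldimethylsilyloxy)-3-(3-methylbut-2-en-1-yl)phenyl]methyl}-4-[4-(tert-butyldimethylsilyloxy)phenyl]-4,5-dihydroisoxazole-5-carboxylic acid
Product: 16 methyl (4R,5R)-3-{[4-(tert-butyldimethylsilyloxy)-3-(3-methylbut-2-en-1-yl)phenyl]methyl}-4-[4-(tert-butyldimethylsilyloxy)phenyl]-4,5-dihydroisoxazole-5-carboxylate
Conditions: Me3SiCHN2 (hexane solution), PhMe/MeOH (4:1), 0 °C
Reagents that add atoms: trimethylsilyldiazomethane, C[Si](C)(C)C=[N+]=[N-]
Why: Diazoalkane esterification of a carboxylic acid is neutral and base-free, so the acidic ring C4–H and C5–H positions are not disturbed.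

Step 11
Reactants: 16 methyl (4R,5R)-3-{[4-(tert-butyldimethylsilyloxy)-3-(3-methylbut-2-en-1-yl)phenyl]methyl}-4-[4-(tert-butyldimethylsilyloxy)phenyl]-4,5-dihydroisoxazole-5-carboxylate
Product: 17 methyl (4R,5R)-3-{[4-hydroxy-3-(3-methylbut-2-en-1-yl)phenyl]methyl}-4-(4-hydroxyphenyl)-4,5-dihydroisoxazole-5-carboxylate
Conditions: Bu4NF (2.5 equiv), AcOH (2.5 equiv), THF, 0 °C
Reagents that add atoms: none
Why: Fluoride cleavage of aryl silyl ethers is fast even when buffered with acetic acid, and it is placed before ring opening so that the base-sensitive aldol is still masked while fluoride is present.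

Step 12
Reactants: 17 methyl (4R,5R)-3-{[4-hydroxy-3-(3-methylbut-2-en-1-yl)phenyl]methyl}-4-(4-hydroxyphenyl)-4,5-dihydroisoxazole-5-carboxylate
Product: 19 methyl (2R,3S)-2-hydroxy-3-(4-hydroxyphenyl)-5-[4-hydroxy-3-(3-methylbut-2-en-1-yl)phenyl]-4-oxopentanoate, via hydroxy imine 18 (not isolated)
Conditions: Mo(CO)6 (1.2 equiv), MeCN/H2O (15:1), 80 °C
Reagents that add atoms: water, O
Why: Reductive N–O cleavage of a 2-isoxazoline by Mo(CO)6 in wet acetonitrile gives the N–H imine, which hydrolyses in the same pot to the β-hydroxy ketone; the alkene, ester and phenols are inert to it, and no bond to C2 or C3 is broken, so the configuration set in step 8 is carried over (C3 is named S in the ketone only because the priority order changes).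

**Compound list**

1 | methyl 2-(3-bromo-4-hydroxyphenyl)acetate | COC(=O)Cc1ccc(O)c(Br)c1 | starting material
2 | methyl 2-[3-bromo-4-(tert-butyldimethylsilyloxy)phenyl]acetate | COC(=O)Cc1ccc(O[Si](C)(C)C(C)(C)C)c(Br)c1 | intermediate
3 | tributyl(3-methylbut-2-en-1-yl)stannane | CCCC[Sn](CCCC)(CCCC)CC=C(C)C | starting material
4 | methyl 2-[4-(tert-butyldimethylsilyloxy)-3-(3-methylbut-2-en-1-yl)phenyl]acetate | COC(=O)Cc1ccc(O[Si](C)(C)C(C)(C)C)c(CC=C(C)C)c1 | intermediate
5 | 2-[4-(tert-butyldimethylsilyloxy)-3-(3-methylbut-2-en-1-yl)phenyl]acetaldehyde | O=CCc1ccc(O[Si](C)(C)C(C)(C)C)c(CC=C(C)C)c1 | intermediate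
6 | 2-[4-(tert-butyldimethylsilyloxy)-3-(3-methylbut-2-en-1-yl)phenyl]acetaldehyde oxime (E/Z mixture) | ON=CCc1ccc(O[Si](C)(C)C(C)(C)C)c(CC=C(C)C)c1 | intermediate
7 | N-hydroxy-2-[4-(tert-butyldimethylsilyloxy)-3-(3-methylbut-2-en-1-yl)phenyl]acetimidoyl chloride | ON=C(Cl)Cc1ccc(O[Si](C)(C)C(C)(C)C)c(CC=C(C)C)c1 | intermediate
8 | methyl (E)-3-(4-hydroxyphenyl)prop-2-enoate (methyl p-coumarate) | COC(=O)/C=C/c1ccc(O)cc1 | starting material
9 | methyl (E)-3-[4-(tert-butyldimethylsilyloxy)phenyl]prop-2-enoate | COC(=O)/C=C/c1ccc(O[Si](C)(C)C(C)(C)C)cc1 | intermediate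
10 | (E)-3-[4-(tert-butyldimethylsilyloxy)phenyl]prop-2-en-1-ol | OC/C=C/c1ccc(O[Si](C)(C)C(C)(C)C)cc1 | intermediate
11 | ethylzinc (E)-3-[4-(tert-butyldimethylsilyloxy)phenyl]prop-2-en-1-olate | CC[Zn]OC/C=C/c1ccc(O[Si](C)(C)C(C)(C)C)cc1 | intermediate
12 | 2-[4-(tert-butyldimethylsilyloxy)-3-(3-methylbut-2-en-1-yl)phenyl]acetonitrile oxide | [O-][N+]#CCc1ccc(O[Si](C)(C)C(C)(C)C)c(CC=C(C)C)c1 | intermediate
13 | [(4R,5R)-3-{[4-(tert-butyldimethylsilyloxy)-3-(3-methylbut-2-en-1-yl)phenyl]methyl}-4-[4-(tert-butyldimethylsilyloxy)phenyl]-4,5-dihydroisoxazol-5-yl]methanol | OC[C@@H]1ON=C(Cc2ccc(O[Si](C)(C)C(C)(C)C)c(CC=C(C)C)c2)[C@H]1c3ccc(O[Si](C)(C)C(C)(C)C)cc3 | intermediate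
14 | (4R,5R)-3-{[4-(tert-butyldimethylsilyloxy)-3-(3-methylbut-2-en-1-yl)phenyl]methyl}-4-[4-(tert-butyldimethylsilyloxy)phenyl]-4,5-dihydroisoxazole-5-carbaldehyde | O=C[C@@H]1ON=C(Cc2ccc(O[Si](C)(C)C(C)(C)C)c(CC=C(C)C)c2)[C@H]1c3ccc(O[Si](C)(C)C(C)(C)C)cc3 | intermediate
15 | (4R,5R)-3-{[4-(tert-butyldimethylsilyloxy)-3-(3-methylbut-2-en-1-yl)phenyl]methyl}-4-[4-(tert-butyldimethylsilyloxy)phenyl]-4,5-dihydroisoxazole-5-carboxylic acid | OC(=O)[C@@H]1ON=C(Cc2ccc(O[Si](C)(C)C(C)(C)C)c(CC=C(C)C)c2)[C@H]1c3ccc(O[Si](C)(C)C(C)(C)C)cc3 | intermediate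
16 | methyl (4R,5R)-3-{[4-(tert-butyldimethylsilyloxy)-3-(3-methylbut-2-en-1-yl)phenyl]methyl}-4-[4-(tert-butyldimethylsilyloxy)phenyl]-4,5-dihydroisoxazole-5-carboxylate | COC(=O)[C@@H]1ON=C(Cc2ccc(O[Si](C)(C)C(C)(C)C)c(CC=C(C)C)c2)[C@H]1c3ccc(O[Si](C)(C)C(C)(C)C)cc3 | intermediate
17 | methyl (4R,5R)-3-{[4-hydroxy-3-(3-methylbut-2-en-1-yl)phenyl]methyl}-4-(4-hydroxyphenyl)-4,5-dihydroisoxazole-5-carboxylate | COC(=O)[C@@H]1ON=C(Cc2ccc(O)c(CC=C(C)C)c2)[C@H]1c3ccc(O)cc3 | intermediate
18 | methyl (2R,3R)-2-hydroxy-3-(4-hydroxyphenyl)-5-[4-hydroxy-3-(3-methylbut-2-en-1-yl)phenyl]-4-iminopentanoate | COC(=O)[C@H](O)[C@@H](C(=N)Cc1ccc(O)c(CC=C(C)C)c1)c1ccc(O)cc1 | intermediate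
19 | methyl (2R,3S)-2-hydroxy-3-(4-hydroxyphenyl)-5-[4-hydroxy-3-(3-methylbut-2-en-1-yl)phenyl]-4-oxopentanoate | COC(=O)[C@H](O)[C@@H](C(=O)Cc1ccc(O)c(CC=C(C)C)c1)c1ccc(O)cc1 | target

**Step count**

Total: 12 steps. Longest linear sequence: 10 steps (steps 1–5, then 8–12); the ring A arm contributes steps 6–7.

**Steps most likely to fail**

Step 8. The aryl-conjugated, electron-rich alkene is less well matched to the zinc tartrate template than alkyl-substituted allylic alkoxides. Facial discrimination may therefore be incomplete, some regiochemical leakage towards oxygen at the aryl-bearing carbon is possible, and the unhindered nitrile oxide may dimerise. Fallback, setting out from 7 and 10: the cycloaddition is run as the racemic magnesium-alkoxide-directed variant (EtMgBr, 2 equiv, CH2Cl2, 0 °C), in which the harder magnesium alkoxide gives the strongest known acceleration and regiocontrol, to give the racemic trans-isoxazoline methanol F1. Acetylation (Ac2O, pyridine, DMAP) gives the racemic acetate F2. A lipase selected by screening (Burkholderia cepacia lipase, Candida antarctica lipase B, porcine pancreatic lipase) for faster hydrolysis of the (4R,5R)-ester in pH 7 phosphate buffer/acetone then releases the (4R,5R)-alcohol, which is 13, and leaves the (4S,5S)-acetate F3 behind. The route is rejoined at 13.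

Step 12. The product is an α-aryl β-hydroxy ketone. At 80 °C the transient N–H imine can tautomerise to its enamine and the ketone can enolise, which would erode the C3 configuration, and loss of water across C2–C3 can compete. Fallback, setting out from 16: the N–O bond is hydrogenolysed at room temperature (Raney Ni, H2 1 atm, B(OH)3, MeOH/THF/H2O) and stopped at full conversion so that the trisubstituted prenyl alkene is retained. This gives the bis-silyl β-hydroxy ketone F4, whose phenols are then freed under cold acidic fluoride (HF·pyridine, THF/pyridine, 0 °C) to arrive at 19.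

Step 2. The unsymmetrical prenyl group may be transferred with allylic transposition, giving the 1,1-dimethylallyl isomer alongside the prenyl arene. Fallback, setting out from 2: Stille coupling with allyltributylstannane (Pd(PPh3)4, DMF, 95 °C), where no regiochemical question arises, gives methyl 2-[3-allyl-4-(tert-butyldimethylsilyloxy)phenyl]acetate F5. Cross-metathesis with 2-methylbut-2-ene (second-generation Grubbs catalyst, CH2Cl2, 40 °C) converts the allyl into the prenyl group and returns to 4.

**Further compounds**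

F1 | step 8 | racemic trans-[3-{[4-(tert-butyldimethylsilyloxy)-3-(3-methylbut-2-en-1-yl)phenyl]methyl}-4-[4-(tert-butyldimethylsilyloxy)phenyl]-4,5-dihydroisoxazol-5-yl]methanol (both enantiomers written) | OC[C@@H]1ON=C(Cc2ccc(O[Si](C)(C)C(C)(C)C)c(CC=C(C)C)c2)[C@H]1c3ccc(O[Si](C)(C)C(C)(C)C)cc3.OC[C@H]1ON=C(Cc2ccc(O[Si](C)(C)C(C)(C)C)c(CC=C(C)C)c2)[C@@H]1c3ccc(O[Si](C)(C)C(C)(C)C)cc3
F2 | step 8 | racemic trans-[3-{[4-(tert-butyldimethylsilyloxy)-3-(3-methylbut-2-en-1-yl)phenyl]methyl}-4-[4-(tert-butyldimethylsilyloxy)phenyl]-4,5-dihydroisoxazol-5-yl]methyl acetate (both enantiomers written) | CC(=O)OC[C@@H]1ON=C(Cc2ccc(O[Si](C)(C)C(C)(C)C)c(CC=C(C)C)c2)[C@H]1c3ccc(O[Si](C)(C)C(C)(C)C)cc3.CC(=O)OC[C@H]1ON=C(Cc2ccc(O[Si](C)(C)C(C)(C)C)c(CC=C(C)C)c2)[C@@H]1c3ccc(O[Si](C)(C)C(C)(C)C)cc3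
F3 | step 8 | [(4S,5S)-3-{[4-(tert-butyldimethylsilyloxy)-3-(3-methylbut-2-en-1-yl)phenyl]methyl}-4-[4-(tert-butyldimethylsilyloxy)phenyl]-4,5-dihydroisoxazol-5-yl]methyl acetate | CC(=O)OC[C@H]1ON=C(Cc2ccc(O[Si](C)(C)C(C)(C)C)c(CC=C(C)C)c2)[C@@H]1c3ccc(O[Si](C)(C)C(C)(C)C)cc3
F4 | step 12 | methyl (2R,3S)-5-[4-(tert-butyldimethylsilyloxy)-3-(3-methylbut-2-en-1-yl)phenyl]-3-[4-(tert-butyldimethylsilyloxy)phenyl]-2-hydroxy-4-oxopentanoate | COC(=O)[C@H](O)[C@@H](C(=O)Cc1ccc(O[Si](C)(C)C(C)(C)C)c(CC=C(C)C)c1)c1ccc(O[Si](C)(C)C(C)(C)C)cc1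
F5 | step 2 | methyl 2-[3-allyl-4-(tert-butyldimethylsilyloxy)phenyl]acetate | COC(=O)Cc1ccc(O[Si](C)(C)C(C)(C)C)c(CC=C)c1
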